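The route rests on cutting the C2–C1' bond at the dihydrofuran ring. The feature exploited is that C1' sits on C2 cis to the oxygen on C3 and carries both a =CH2 and an oxygenated CH2. That pattern is a propargyl group hung from the C3 oxygen through silicon. In one operation a C2 radical closes 6-exo-dig onto the internal alkyne carbon. This forms C2–C1', the exocyclic methylene, the C2 configuration and a temporary oxasilinane ring whose Si–CH2 bond later becomes CH2OH. The precursor is the dimethyl(propargyl)silyl ether of an enantioenriched 5-acetyl-6-(methoxymethoxy)-2-(phenylselanyl)-2,3-dihydrobenzofuran-3-ol. It is built from 4,6-diacetylresorcinol, so the acetyl group is in place from the start.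

Key step: step 7

Remark on the chemistry: benzofuran numbering (O1, C2, C3, C3a, C4–C7, C7a) is used for all bicyclic compounds, and the side chain is C1' (alkene carbon on C2), C2' (=CH2) and C3' (CH2O). The target is read as (2R,3R), with C1' and the C3 oxygen cis and a Z (angelate) ester. The C2 configuration of 5, 6 and 11 is erased in step 7.

Step 1
Reactants: 1 4,6-diacetylresorcinol
Product: 3 5-acetyl-6-hydroxybenzofuran-3(2H)-one, via bromoketone 2 (not isolated)
Conditions: CuBr2 (1.8 equiv), EtOAc/CHCl3 1:1, reflux; filter, concentrate; then NaOAc, EtOH, reflux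
Reagents that add atoms: copper dibromide, [Cu+2].[Br-].[Br-] (its bromine stays only in 2)
Why: Heterogeneous CuBr2 performs the α-bromination of hydroxyacetophenones at the side chain without touching the ring, the two acetyl groups of 1 are equivalent so that a slight deficit of CuBr2 limits double bromination, and the ortho phenol then displaces bromide in an intramolecular Williamson etherification (5-exo-tet) that leaves the second acetyl at C5 and its chelated phenol at C6 with no regiochemical ambiguity.

Step 2
Reactants: 3 5-acetyl-6-hydroxybenzofuran-3(2H)-one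
Product: 4 5-acetyl-6-(methoxymethoxy)benzofuran-3(2H)-one
Conditions: MOMCl (1.2 equiv), i-Pr2NEt (1.5 equiv), CH2Cl2, 0 °C to rt
Reagents that add atoms: chloromethyl methyl ether (MOMCl), COCCl
Why: Williamson-type O-alkylation of the most acidic site, the C6 phenol, by the reactive α-chloro ether under a hindered amine base that is too weak to enolise either ketone to a useful extent.

Step 3
Reactants: 4 5-acetyl-6-(methoxymethoxy)benzofuran-3(2H)-one
Product: 5 5-acetyl-6-(methoxymethoxy)-2-(phenylselanyl)benzofuran-3(2H)-one (racemic and configurationally labile at C2)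
Conditions: PhSeCl (1.0 equiv), pyridine (1.2 equiv), CH2Cl2, 0 °C to rt
Reagents that add atoms: benzeneselenenyl chloride (PhSeCl), Cl[Se]c1ccccc1
Why: Electrophilic α-selenenylation of a ketone through its enol works here because C2–H is by far the most acidic C–H (its enol is an aromatic 3-hydroxybenzofuran), so that buffered PhSeCl reacts there and not at the acetyl methyl group, and one equivalent of reagent should stop at the monoselenide.

Step 4
Reactants: 5 5-acetyl-6-(methoxymethoxy)-2-(phenylselanyl)benzofuran-3(2H)-one
Product: 6 1-[(2R,3R)-3-hydroxy-6-(methoxymethoxy)-2-(phenylselanyl)-2,3-dihydrobenzofuran-5-yl]ethanone (OH and SePh cis)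
Conditions: RuCl[(S,S)-TsDPEN](p-cymene) (1 mol %), HCO2H/Et3N 5:2, EtOAc, rt, stopped when 5 is consumed
Reagents that add atoms: none
Why: This is a Noyori–Ikariya asymmetric transfer hydrogenation under dynamic kinetic resolution, a reaction type established for 2-substituted benzofuran-3(2H)-ones, in which C2 epimerises through the aromatic enol, the (S,S) catalyst places the fused arene against its p-cymene ligand and delivers hydride anti to selenium to set C3 as R, and the ring ketone activated by its α-oxygen and α-selenium should be consumed well before the electron-rich ortho-substituted acetyl group.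

Step 5
Reactants: 7 propargyl bromide; 8 dichlorodimethylsilane
Product: 10 chlorodimethyl(prop-2-ynyl)silane, via allenylmagnesium bromide 9 (not isolated)
Conditions: 7, Mg, ZnBr2 (cat.), Et2O, 0 °C; then cannulated into 8 (3 equiv), Et2O, −78 °C to rt; fractional distillation
Reagents that add atoms: magnesium, [Mg] (stays only in 9)
Why: Grignard formation from propargyl bromide gives the allenyl metal species, which is silylated at its γ carbon (SE2' substitution at a chlorosilane) to give the propargylsilane, while inverse addition into excess 8 suppresses double substitution as well as acetylide formation and distillation removes any allenyl isomer.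

Step 6
Reactants: 6 (2R,3R)-selenide alcohol; 10 chlorodimethyl(prop-2-ynyl)silane
Product: 11 (2R,3R)-5-acetyl-6-(methoxymethoxy)-2-(phenylselanyl)-2,3-dihydrobenzofuran-3-yl dimethyl(prop-2-ynyl)silyl ether
Conditions: 10 (1.3 equiv), imidazole (2 equiv), CH2Cl2, 0 °C; filtration through Et3N-washed SiO2, used at once
Reagents that add atoms: none
Why: Standard imidazole-promoted silyl ether formation at the only free hydroxyl group is placed directly before the radical step so that the labile dimethylsilyl ether never meets acid, fluoride, palladium or untreated silica, and no stereocentre is touched.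

Step 7
Reactants: 11 propargylsilyl ether selenide
Product: 12 cis-fused tricyclic siloxane in which a 1,2-oxasilinane ring (O–SiMe2–CH2–C(=CH2)) spans O3 and C2 of (2R,3R)-5-acetyl-6-(methoxymethoxy)-2,3-dihydrobenzofuran
Conditions: Bu3SnH (1.4 equiv) and AIBN (0.2 equiv) in PhH, syringe pump over 8 h into 11 (3 mM) in degassed PhH, reflux; hexane/MeCN partition, short pad of Et3N-washed SiO2 to remove tin and selenium residues
Reagents that add atoms: none
Why: Proposed new method: the tributyltin radical abstracts the phenylselanyl group of 11 to give the α-aryloxy C2 radical, which adds to the internal alkyne carbon of the propargylsilane held on O3, and the terminal vinyl radical so formed takes hydrogen from Bu3SnH to leave the exocyclic methylene and carry the chain. The closest known reaction type is the silicon-tethered cyclisation of selenide-derived β-silyloxy or anomeric radicals onto vinylsilyl, allylsilyl and alkynylsilyl ethers followed by Tamao oxidation, whereas a propargylsilyl acceptor has not been used in this way. The one new ring, the 1,2-oxasilinane made of C2, C3, O, Si, CH2 and C1', closes in the 6-exo-dig mode. The one new stereocentre, C2, is controlled by the tether, because a six-membered ring can span the C2–C3 bond of the five-membered ring only in cis fashion, so C1' enters on the face of the C3 oxygen whatever the configuration of the selenide. The step needs exo over 7-endo regioselectivity and cyclisation over premature reduction or alkyne hydrostannation: the first is favoured because the endo mode must bend the linear alkyne into the forming ring, and the second by slow addition at high dilution, where irreversible selenium abstraction should outrun the reversible addition of tin radicals to the alkyne. The aryl ketone, the MOM ether and the Si–O bond are inert to neutral tin hydride conditions.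

Step 8
Reactants: 12 tricyclic siloxane
Product: 13 1-[(2R,3R)-3-hydroxy-2-(3-hydroxyprop-1-en-2-yl)-6-(methoxymethoxy)-2,3-dihydrobenzofuran-5-yl]ethanone (cis diol)
Conditions: 30% aq H2O2, KF, KHCO3, THF/MeOH 1:1, rt
Reagents that add atoms: hydrogen peroxide, OO
Why: In this Tamao oxidation fluoride-assisted peroxide attack on silicon moves the allylic CH2 from Si to O without allylic transposition and both Si–O bonds are hydrolysed, as is known for cyclic allylsiloxanes, so the stereocentres are untouched, and the earlier removal of selenium residues prevents perseleninic acid chemistry at the ketone or alkene.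

Step 9
Reactants: 13 cis diol
Product: 14 2-[(2R,3R)-5-acetyl-3-hydroxy-6-(methoxymethoxy)-2,3-dihydrobenzofuran-2-yl]allyl acetate
Conditions: AcCl (1.1 equiv), 2,4,6-collidine, CH2Cl2, −78 °C
Reagents that add atoms: acetyl chloride, CC(=O)Cl
Why: In this sterically controlled acylation acetyl chloride with the hindered base collidine at low temperature should esterify the open primary allylic alcohol much faster than the secondary C3 carbinol flanked by the cis C2 substituent.

Step 10
Reactants: 14 C3 alcohol acetate; 15 angelic acid
Product: 17 (2R,3R)-5-acetyl-2-(3-acetoxyprop-1-en-2-yl)-6-(methoxymethoxy)-2,3-dihydrobenzofuran-3-yl (Z)-2-methylbut-2-enoate, via mixed anhydride 16 (not isolated)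
Conditions: 15 (3 equiv), 2,4,6-Cl3C6H2COCl (3 equiv), Et3N (6 equiv), PhMe, rt; then 14, 75 °C, no DMAP
Reagents that add atoms: 2,4,6-trichlorobenzoyl chloride, O=C(Cl)c1c(Cl)cc(Cl)cc1Cl (stays only in 16)
Why: In this Yamaguchi esterification the hindered aroyl end of 16 directs the C3 alcohol to the angeloyl carbonyl, leaving out nucleophilic catalysts avoids the addition–elimination path that turns angelates (Z) into tiglates (E), and the C3–O bond is not broken so that the configuration is retained.

Step 11
Reactants: 17 MOM-protected angelate
Product: 18 (2R,3R)-5-acetyl-2-(3-acetoxyprop-1-en-2-yl)-6-hydroxy-2,3-dihydrobenzofuran-3-yl (Z)-2-methylbut-2-enoate (CNP0323250.1)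
Conditions: NaHSO4·SiO2, CH2Cl2, rt
Reagents that add atoms: none
Why: Acetal hydrolysis of a phenolic MOM ether on a mild solid acid is selective for aryl acetals over esters, the departing phenol is stabilised by hydrogen bonding to the C5 acetyl group, and the same acetyl group draws electron density from O1 and the C6 oxygen and thus slows ionisation of the benzylic C3 angelate.

Compound list
1 | 4,6-diacetylresorcinol | CC(=O)c1cc(C(C)=O)c(O)cc1O | starting material
2 | 1-(5-acetyl-2,4-dihydroxyphenyl)-2-bromoethanone | CC(=O)c1cc(C(=O)CBr)c(O)cc1O | intermediate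
3 | 5-acetyl-6-hydroxybenzofuran-3(2H)-one | CC(=O)c1cc2c(cc1O)OCC2=O | intermediate
4 | 5-acetyl-6-(methoxymethoxy)benzofuran-3(2H)-one | CC(=O)c1cc2c(cc1OCOC)OCC2=O | intermediate
5 | 5-acetyl-6-(methoxymethoxy)-2-(phenylselanyl)benzofuran-3(2H)-one, racemic | CC(=O)c1cc2c(cc1OCOC)OC([Se]c1ccccc1)C2=O | intermediate
6 | 1-[(2R,3R)-3-hydroxy-6-(methoxymethoxy)-2-(phenylselanyl)-2,3-dihydrobenzofuran-5-yl]ethanone | O[C@@H]1c2cc(C(C)=O)c(OCOC)cc2O[C@@H]1[Se]c1ccccc1 | intermediate
7 | propargyl bromide | C#CCBr | starting material
8 | dichlorodimethylsilane | C[Si](C)(Cl)Cl | starting material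
9 | allenylmagnesium bromide | C=C=C[Mg]Br | intermediate
10 | chlorodimethyl(prop-2-ynyl)silane | C#CC[Si](C)(C)Cl | intermediate
11 | (2R,3R)-5-acetyl-6-(methoxymethoxy)-2-(phenylselanyl)-2,3-dihydrobenzofuran-3-yl dimethyl(prop-2-ynyl)silyl ether | C#CC[Si](C)(C)O[C@@H]1c2cc(C(C)=O)c(OCOC)cc2O[C@@H]1[Se]c1ccccc1 | intermediate
12 | cis-fused tricyclic siloxane with exocyclic methylene at C1', (2R,3R) in benzofuran numbering | C=C1C[Si](C)(C)O[C@@H]2c3cc(C(C)=O)c(OCOC)cc3O[C@H]12 | intermediate
13 | 1-[(2R,3R)-3-hydroxy-2-(3-hydroxyprop-1-en-2-yl)-6-(methoxymethoxy)-2,3-dihydrobenzofuran-5-yl]ethanone | C=C(CO)[C@H]1Oc2cc(OCOC)c(C(C)=O)cc2[C@H]1O | intermediate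
14 | 2-[(2R,3R)-5-acetyl-3-hydroxy-6-(methoxymethoxy)-2,3-dihydrobenzofuran-2-yl]allyl acetate | C=C(COC(C)=O)[C@H]1Oc2cc(OCOC)c(C(C)=O)cc2[C@H]1O | intermediate
15 | angelic acid, (Z)-2-methylbut-2-enoic acid | C/C=C(/C)C(=O)O | starting material
16 | angelic 2,4,6-trichlorobenzoic anhydride | C/C=C(/C)C(=O)OC(=O)c1c(Cl)cc(Cl)cc1Cl | intermediate
17 | (2R,3R)-5-acetyl-2-(3-acetoxyprop-1-en-2-yl)-6-(methoxymethoxy)-2,3-dihydrobenzofuran-3-yl (Z)-2-methylbut-2-enoate | C=C(COC(C)=O)[C@H]1Oc2cc(OCOC)c(C(C)=O)cc2[C@H]1OC(=O)/C(C)=C\C | intermediate
18 | (2R,3R)-5-acetyl-2-(3-acetoxyprop-1-en-2-yl)-6-hydroxy-2,3-dihydrobenzofuran-3-yl (Z)-2-methylbut-2-enoate | C=C(COC(C)=O)[C@H]1Oc2cc(O)c(C(C)=O)cc2[C@H]1OC(=O)/C(C)=C\C | target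

Total step count: 11. Longest linear sequence: 10 (steps 1–4 and 6–11). Step 5 is a one-step side branch.

Steps most likely to fail

Step 7 (new method). Four things may go wrong:
- The C2 radical may take hydrogen from Bu3SnH before the slow ring closure.
- The long Si–O and Si–C bonds may open the 7-endo mode.
- Tin radicals may add to the terminal alkyne.
- The radical may expel the silyloxy group and aromatise.

The fallback uses known chemistry only, sets out from 4 and comes back at 13. The C2–C1' bond is made at the ketone stage by palladium-catalysed α-alkenylation of the C2 enolate with 2-bromopropene (Pd2(dba)3, P(t-Bu)3, K3PO4, PhMe). This gives 5-acetyl-6-(methoxymethoxy)-2-(prop-1-en-2-yl)benzofuran-3(2H)-one F1. The transfer hydrogenation of step 4 under dynamic kinetic resolution then gives the cis (2R,3R) 2-isopropenyl-3-ol F2. Allylic oxidation of its methyl group (SeO2 cat., t-BuOOH, CH2Cl2) gives diol 13.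

Step 4. Hydride transfer to the C5 acetyl may compete. Selenium may be lost or passed between enolates in the amine medium, and it may slow the ruthenium catalyst. Conversion and enantiopurity would then suffer. The fallback sets out from 5 and comes back at 6, and it replaces asymmetric catalysis at the ketone by resolution at the alcohol. NaBH4/CeCl3·7H2O (MeOH/CH2Cl2, −78 °C) reduces the activated ring ketone anti to selenium to the racemic cis alcohol, that is 6 together with its (2S,3S) enantiomer F3. Acylative kinetic resolution with (R)-benzotetramisole, propanoic anhydride and i-Pr2NEt (CHCl3, 0 °C) should convert F3 into the (2S,3S) propanoate F4 and leave 6, which is separated by chromatography.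

Step 10. The activated angeloyl donor may isomerise from Z to E. Acylation of the hindered cis carbinol may be slow, and long heating may dehydrate the 3-ol towards the benzofuran. The fallback sets out from 14 and comes back at 17, and it builds the Z alkene on the ester instead of transferring it. Saponification (LiOH, THF/H2O, 0 °C) of commercial methyl 2-[bis(2,2,2-trifluoroethoxy)phosphoryl]propanoate gives 2-[bis(2,2,2-trifluoroethoxy)phosphoryl]propanoic acid F5. Carbodiimide coupling with 14 (EDC, cat. DMAP, CH2Cl2, 0 °C) gives the C3 phosphonopropanoate F6. Still–Gennari olefination (KN(SiMe3)2, 18-crown-6, THF, −78 °C, then acetaldehyde) gives 17 with the Z geometry set kinetically.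

Further compounds
F1 | step 7 | 5-acetyl-6-(methoxymethoxy)-2-(prop-1-en-2-yl)benzofuran-3(2H)-one, racemic and labile at C2 | C=C(C)C1Oc2cc(OCOC)c(C(C)=O)cc2C1=O
F2 | step 7 | 1-[(2R,3R)-3-hydroxy-6-(methoxymethoxy)-2-(prop-1-en-2-yl)-2,3-dihydrobenzofuran-5-yl]ethanone | C=C(C)[C@H]1Oc2cc(OCOC)c(C(C)=O)cc2[C@H]1O
F3 | step 4 | 1-[(2S,3S)-3-hydroxy-6-(methoxymethoxy)-2-(phenylselanyl)-2,3-dihydrobenzofuran-5-yl]ethanone | O[C@H]1c2cc(C(C)=O)c(OCOC)cc2O[C@H]1[Se]c1ccccc1
F4 | step 4 | (2S,3S)-5-acetyl-6-(methoxymethoxy)-2-(phenylselanyl)-2,3-dihydrobenzofuran-3-yl propanoate | CCC(=O)O[C@H]1c2cc(C(C)=O)c(OCOC)cc2O[C@H]1[Se]c1ccccc1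
F5 | step 10 | 2-[bis(2,2,2-trifluoroethoxy)phosphoryl]propanoic acid | CC(C(=O)O)P(=O)(OCC(F)(F)F)OCC(F)(F)F
F6 | step 10 | (2R,3R)-5-acetyl-2-(3-acetoxyprop-1-en-2-yl)-6-(methoxymethoxy)-2,3-dihydrobenzofuran-3-yl 2-[bis(2,2,2-trifluoroethoxy)phosphoryl]propanoate, epimers at the phosphonate carbon | C=C(COC(C)=O)[C@H]1Oc2cc(OCOC)c(C(C)=O)cc2[C@H]1OC(=O)C(C)P(=O)(OCC(F)(F)F)OCC(F)(F)F
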